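**Plan**

- Retrosynthesis: cut the senecioate C–O bond and the axial C4 CH2–O bond, then C8–C17 and C8–OH (back to a C8 ketone), then C11=C12 (Wittig, C12–C15 from a chiral lactone), then C5–C10 and C8–C9 together (intramolecular Diels–Alder), and last C10–CH3/C9–C11 (alkyne carboalumination–carboxylation) and C6=C7 of the enal (cross-metathesis).
- Forward: diethyl allylmalonate is elaborated to the acyclic trienimide 14 (steps 1–7); rings A and B close at once (step 8); the C12–C15 chain is joined at C11 (step 13); the C8 carbinol is built (steps 15–19); the two C4 arms are told apart last (steps 21–24).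
- Enabling feature: the trans-fused rings A and B with the angular C10 methyl next to C9 map C9–C10(CH3)–C11 onto an (E)-β-methyl enoyl dienophile, tied through C1–C3 and the bis(oxymethyl) carbon C4 to a C5–C8 1-silyloxydiene.
- Stereochemistry: C5, C9 and C10 from the endo, auxiliary-controlled cycloaddition; C13 from (S)-4-methyldihydrofuran-2(3H)-one; C8 from epoxidation anti to the axial C10 methyl and hydride opening; C4 from acylation of the less hindered equatorial arm.

Key step: step 8

Remark: atoms carry labdane numbers (C1–C10 decalin, C4 the carbon with the two oxymethyl arms, C10 the angular-methyl carbon, C11–C15 the side chain, C17 the C8 methyl), "up" means the face of the C10 methyl, and (S)-4-methyldihydrofuran-2(3H)-one is assumed to be purchasable.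

**Step 1**
Reactants: 1 diethyl 2-allylmalonate; 2 5-chloropent-1-yne
Product: 3 diethyl 2-allyl-2-(pent-4-yn-1-yl)malonate
Conditions: NaH, DMF, 0 °C; then 2, NaI (cat.), 70 °C
Reagents that add atoms: none
Why: Malonate alkylation (SN2, iodide-catalysed) of the sodium enolate of 1 by the primary chloride makes the future C4 quaternary and brings in C1–C3 plus the alkyne that becomes C9/C10, the terminal alkyne being far less acidic than the malonate.

**Step 2**
Reactants: 3 diethyl 2-allyl-2-(pent-4-yn-1-yl)malonate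
Product: 4 2-allyl-2-(pent-4-yn-1-yl)propane-1,3-diol
Conditions: LiAlH4, THF, 0 °C → rt; aq. NaOH work-up
Reagents that add atoms: none
Why: Hydride reduction of both esters gives the 2,2-disubstituted propane-1,3-diol, and the isolated alkene and alkyne are inert to LiAlH4.

**Step 3**
Reactants: 4 2-allyl-2-(pent-4-yn-1-yl)propane-1,3-diol
Product: 5 5-allyl-2,2-di-tert-butyl-5-(pent-4-yn-1-yl)-1,3,2-dioxasilinane
Conditions: tBu2Si(OTf)2, 2,6-lutidine, CH2Cl2, 0 °C → rt
Reagents that add atoms: di-tert-butylsilyl bis(trifluoromethanesulfonate) CC(C)(C)[Si](OS(=O)(=O)C(F)(F)F)(OS(=O)(=O)C(F)(F)F)C(C)(C)C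
Why: Silylene formation ties the two enantiotopic hydroxymethyl arms into a six-membered ring that should tolerate AlMe3, Lewis acid, ylides, mild acid and hydride and is removed later with fluoride.

**Step 4**
Reactants: 5 5-allyl-2,2-di-tert-butyl-5-(pent-4-yn-1-yl)-1,3,2-dioxasilinane
Product: 8 (2E)-6-(5-allyl-2,2-di-tert-butyl-1,3,2-dioxasilinan-5-yl)-3-methylhex-2-enoic acid, via alkenyldimethylalane 6 (not isolated), via lithium alkenylalanate 7 (not isolated)
Conditions: AlMe3 (2.5 equiv), Cp2ZrCl2 (0.25 equiv), CH2Cl2, rt; evaporate volatiles; n-BuLi, hexane–THF, 0 °C; CO2, −78 °C → rt; 1 M HCl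
Reagents that add atoms: trimethylaluminium C[Al](C)C; carbon dioxide O=C=O
Why: Negishi zirconium-catalysed syn-methylalumination of the terminal alkyne puts the methyl on the internal carbon cis to aluminium, and carboxylation of the derived alanate with retention gives the (E)-β-methyl enoic acid (C10 methyl cis to C11), the monosubstituted alkene reacting far more slowly.

**Step 5**
Reactants: 8 (2E)-6-(5-allyl-2,2-di-tert-butyl-1,3,2-dioxasilinan-5-yl)-3-methylhex-2-enoic acid; 9 (R)-4-benzyloxazolidin-2-one
Product: 11 (4R)-3-[(2E)-6-(5-allyl-2,2-di-tert-butyl-1,3,2-dioxasilinan-5-yl)-3-methylhex-2-enoyl]-4-benzyloxazolidin-2-one, via mixed pivalic anhydride 10 (not isolated)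
Conditions: t-BuCOCl, Et3N, THF, −20 °C; then LiCl, 9, rt
Reagents that add atoms: none
Why: Mixed-anhydride N-acylation of the LiCl/Et3N-activated oxazolidinone attaches the auxiliary at C11 under conditions that should not isomerise or deconjugate the trisubstituted alkene.

**Step 6**
Reactants: 11 the allyl enoyl imide from step 5; 12 (E)-but-2-enal (crotonaldehyde)
Product: 13 (4R)-4-benzyl-3-[(2E)-6-{2,2-di-tert-butyl-5-[(2E)-4-oxobut-2-en-1-yl]-1,3,2-dioxasilinan-5-yl}-3-methylhex-2-enoyl]oxazolidin-2-one
Conditions: 12 (5 equiv), second-generation Hoveyda–Grubbs catalyst RuCl2(H2IMes)(=CH-C6H4-2-OiPr) (5 mol %), CH2Cl2, 40 °C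
Reagents that add atoms: none
Why: Olefin cross-metathesis of the terminal allyl group with excess crotonaldehyde should give the (E)-enal (C5–C8) under thermodynamic control, the electron-poor trisubstituted enoyl alkene being inert to the ruthenium carbene.

**Step 7**
Reactants: 13 the enal imide from step 6
Product: 14 (4R)-4-benzyl-3-[(2E)-6-{2,2-di-tert-butyl-5-[(1E,3E)-4-(triethylsilyloxy)buta-1,3-dien-1-yl]-1,3,2-dioxasilinan-5-yl}-3-methylhex-2-enoyl]oxazolidin-2-one
Conditions: Et3SiOTf, Et3N, CH2Cl2, −78 → 0 °C; rapid filtration through Et3N-deactivated silica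
Reagents that add atoms: triethylsilyl trifluoromethanesulfonate CC[Si](CC)(CC)OS(=O)(=O)C(F)(F)F
Why: Soft γ-enolisation (silyl triflate/amine) of the s-trans enal gives the (1E)-silyl dienol ether, and allylic 1,3-strain from the quaternary C4 on the γ-carbon should direct the new C5=C6 bond to the E geometry that an s-cis diene needs.

**Step 8**
Reactants: 14 the acyclic trienimide from step 7
Product: 15 cycloadduct: trans-fused Δ6-octalin; C4 spiro-linked to the 2,2-di-tert-butyl-1,3,2-dioxasilinane; C10 CH3; C9 C(=O)-[(4R)-4-benzyl-2-oxooxazolidin-3-yl]; C8 OSiEt3; C8-O/C9-C11/C10-CH3 all up and H5 down (10R)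
Conditions: Me2AlCl (1.5 equiv), CH2Cl2, −78 → −20 °C; aq. KNaC4H4O6 work-up
Reagents that add atoms: none
Why: Two-point binding of Me2AlCl to both imide carbonyls gives a cationic aluminium chelate of the s-cis enoyl imide whose C9=C10 bond undergoes a concerted, asynchronous [4+2] cycloaddition with the C5–C8 silyloxydiene, the closest known reaction type being the Lewis-acid-promoted type 1 intramolecular Diels–Alder reaction of N-enoyl oxazolidinone trienes. Ring B (cyclohexene) closes by suprafacial formation of C5–C10 and C8–C9, and ring A closes in the fused mode because the same C5–C10 bond bridges the C1–C4 tether, which adopts a chair. C9 and C10 follow from the (E)-dienophile geometry (C10 methyl and C11 cis), C5 from the endo-carbonyl transition state with the tether anti to the diene (trans fusion), and C8 from the (1E)-enol ether geometry (silyloxy cis to C11; this centre is erased later). The absolute sense is set by the benzyl group of the (R)-auxiliary, which blocks one face of the chelated dienophile so that the diene adds to the other face and the 10R (ent-labdane) series results. The step needs endo over exo and one dienophile face; the Lewis-acid chelate secures both, while the regiochemistry is fixed by the tether and matched by the polarity of the 1-silyloxydiene (C5 nucleophilic, C10 electrophilic). C4 carries two identical oxymethyl arms and is not yet a stereocentre.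

**Step 9**
Reactants: 15 the cycloadduct from step 8
Product: 16 C11 alcohol: trans-fused Δ6-octalin; C4 spiro-silylene; C10 CH3; C9 CH2OH; C8 OSiEt3; substituents at C8/C9/C10 up and H5 down
Conditions: LiBH4, H2O (1 equiv), Et2O, 0 °C; aq. NH4Cl
Reagents that add atoms: none
Why: Reductive cleavage of the N-acyl oxazolidinone (hydride attack at the exocyclic carbonyl) frees the C11 alcohol and returns the auxiliary 9, silyl ethers and the ring alkene being inert.

**Step 10**
Reactants: 16 the C11 alcohol from step 9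
Product: 17 C11 aldehyde: as 16 with C9 CHO
Conditions: Dess–Martin periodinane, NaHCO3, CH2Cl2, 0 °C → rt
Reagents that add atoms: none
Why: Dess–Martin oxidation gives the aldehyde under buffered conditions, and the C9 formyl group already sits in the favoured equatorial position so epimerisation is not a concern.

**Step 11**
Reactants: 18 (S)-4-methyldihydrofuran-2(3H)-one
Product: 19 (S)-4-bromo-3-methylbutanoic acid
Conditions: HBr (33% in AcOH), 60 °C
Reagents that add atoms: hydrogen bromide Br
Why: Acid-mediated lactone opening (SN2 of bromide at the O–CH2 carbon) gives the γ-bromo acid without touching the stereocentre that becomes C13.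

**Step 12**
Reactants: 19 (S)-4-bromo-3-methylbutanoic acid
Product: 20 [(2S)-3-carboxy-2-methylpropyl]triphenylphosphonium bromide
Conditions: PPh3, MeCN, reflux
Reagents that add atoms: triphenylphosphine c1ccc(cc1)P(c1ccccc1)c1ccccc1
Why: Quaternisation of triphenylphosphine (SN2) gives the phosphonium salt that carries C12–C15, as is routine for the unbranched 3-carboxypropyl analogue.

**Step 13**
Reactants: 17 the C11 aldehyde from step 10; 20 [(2S)-3-carboxy-2-methylpropyl]triphenylphosphonium bromide
Product: 22 (3S,4Z)-3-methyl-5-(octalin-9-yl)pent-4-enoic acid: octalin as in 16 (Δ6; C4 spiro-silylene; C8 OSiEt3; C10 CH3), via carboxylate ylide 21 (not isolated)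
Conditions: 20 (2 equiv), NaN(SiMe3)2 (4 equiv), THF, 0 °C; then 17, −78 °C → rt; 1 M HCl to pH 4, 0 °C
Reagents that add atoms: none
Why: Wittig olefination of the hindered aldehyde with the non-stabilised carboxylate ylide forms C11=C12 (Z expected, of no consequence) and brings in C13 with the lactone-derived configuration.

**Step 14**
Reactants: 22 the dienoic acid from step 13
Product: 23 (3R)-3-methyl-5-(decalin-9-yl)pentanoic acid: trans-decalin; C4 spiro-silylene; C8 OSiEt3 axial (up); C10 CH3
Conditions: H2 (1 atm), PtO2, EtOAc, rt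
Reagents that add atoms: none
Why: Heterogeneous hydrogenation saturates both disubstituted alkenes (C6=C7 and C11=C12), and platinum is chosen over palladium to suppress double-bond migration towards the allylic C13 stereocentre and allylic C–O hydrogenolysis.

**Step 15**
Reactants: 23 the saturated silyl ether acid from step 14
Product: 24 C8 alcohol: as 23 with C8 OH (axial; up)
Conditions: AcOH–THF–H2O (3:1:1), rt → 35 °C
Reagents that add atoms: none
Why: Mild acid hydrolysis removes the triethylsilyl ether, while the six-membered di-tert-butylsilylene is expected to survive aqueous acetic acid.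

**Step 16**
Reactants: 24 the C8 alcohol from step 15
Product: 25 C8 ketone: trans-decalin-8-one; C4 spiro-silylene; C10 CH3; C9 equatorial (3R)-4-carboxy-3-methylbutyl chain
Conditions: Dess–Martin periodinane, NaHCO3, CH2Cl2, rt
Reagents that add atoms: none
Why: Dess–Martin oxidation of the axial secondary alcohol gives the ketone, and C9 keeps the thermodynamically favoured equatorial side chain.

**Step 17**
Reactants: 25 the C8 ketone from step 16
Product: 26 8(17)-exocyclic alkene acid: as 25 with C8=CH2
Conditions: Ph3PCH3Br (5 equiv), KOtBu (5 equiv), THF, 65 °C; 1 M HCl to pH 4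
Reagents that add atoms: methyltriphenylphosphonium bromide C[P+](c1ccccc1)(c1ccccc1)c1ccccc1.[Br-]
Why: Wittig methylenation with excess ylide (the first equivalent of base only forms the carboxylate) converts the hindered ketone into the exocyclic alkene, a standard operation on 8-oxo labdanes.

**Step 18**
Reactants: 26 the exocyclic alkene acid from step 17
Product: 27 8,17-epoxide: spiro-oxirane at C8 with the oxygen equatorial (down) and C17 axial (up)
Conditions: mCPBA, NaHCO3, CH2Cl2, 0 °C
Reagents that add atoms: 3-chloroperbenzoic acid OOC(=O)c1cccc(Cl)c1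
Why: Prilezhaev epoxidation should take place from the face opposite the syn-axial C10 methyl (equatorial attack), which sets C8 with oxygen equatorial and C17 axial.

**Step 19**
Reactants: 27 the epoxy acid from step 18
Product: 28 (3R)-5-[8-hydroxy-8,10-dimethyl-4-spiro-silylene-trans-decalin-9-yl]-3-methylpentanoic acid (C8 OH equatorial; C8 CH3 axial)
Conditions: LiEt3BH (5 equiv), THF, 0 °C → rt; 1 M HCl to pH 3, 0 °C
Reagents that add atoms: none
Why: SN2 hydride opening of the epoxide at the primary C17 gives the tertiary carbinol with its axial methyl, and the lithium carboxylate formed first is expected to be inert to triethylborohydride so that C15 stays at the acid level.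

**Step 20**
Reactants: 28 the hydroxy acid from step 19
Product: 29 allyl ester of 28
Conditions: allyl bromide, Cs2CO3, DMF, rt
Reagents that add atoms: allyl bromide C=CCBr
Why: Carboxylate O-alkylation (SN2) masks C15 as an allyl ester under weakly basic conditions in which the tertiary alcohol does not react.

**Step 21**
Reactants: 29 the allyl ester from step 20
Product: 30 triol allyl ester: C4 bis(hydroxymethyl); C8 tertiary OH; C15 allyl ester
Conditions: HF·pyridine, pyridine, THF, 0 °C → rt
Reagents that add atoms: none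
Why: Fluoride cleavage of the silylene under pyridine-buffered conditions releases both C4 hydroxymethyl groups without affecting the ester or the tertiary alcohol.

**Step 22**
Reactants: 30 the triol allyl ester from step 21; 31 3-methylbut-2-enoyl chloride
Product: 32 mono-senecioate: equatorial C4 CH2O-C(=O)CH=C(CH3)2; axial C4 CH2OH; C8 OH; C15 allyl ester
Conditions: 31 (1.05 equiv), 2,4,6-collidine, CH2Cl2, −40 → −10 °C
Reagents that add atoms: none
Why: Kinetically controlled acylation should take the equatorial hydroxymethyl arm, because the axial arm is shielded by the syn-axial C10 methyl, and this fixes the C4 configuration while the tertiary C8 hydroxyl stays free.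

**Step 23**
Reactants: 32 the mono-senecioate from step 22
Product: 33 axial C4 CH2O-C(=S)-imidazol-1-yl derivative of 32
Conditions: 1,1'-thiocarbonyldiimidazole, 4-(dimethylamino)pyridine (cat.), ClCH2CH2Cl, 70 °C
Reagents that add atoms: 1,1'-thiocarbonyldiimidazole S=C(n1ccnc1)n1ccnc1
Why: Thiocarbonylation of the only remaining primary alcohol gives the Barton–McCombie precursor under near-neutral conditions that should not provoke acyl migration.

**Step 24**
Reactants: 33 the imidazolyl thionocarbonate from step 23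
Product: 34 allyl ester of the target (C4 axial CH3)
Conditions: Bu3SnH (3 equiv), AIBN (cat.), toluene, 110 °C
Reagents that add atoms: none
Why: Barton–McCombie radical deoxygenation (stannyl radical addition to C=S, β-scission, hydrogen transfer) turns the axial CH2O arm into the C4 methyl, the high temperature serving the slow fragmentation to a primary neopentyl radical.

**Step 25**
Reactants: 34 the allyl ester from step 24
Product: 35 target acid (4S,5S,8S,9S,10R,13R; labdane numbering)
Conditions: Pd(PPh3)4 (5 mol %), morpholine, THF, rt; dilute acid work-up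
Reagents that add atoms: none
Why: Allyl transfer to morpholine catalysed by zerovalent palladium (Tsuji–Trost deallylation) frees the C15 acid under neutral conditions that leave the senecioate and the tertiary alcohol intact.

**Compound list**

1 | diethyl 2-allylmalonate | C=CCC(C(=O)OCC)C(=O)OCC | starting material
2 | 5-chloropent-1-yne | C#CCCCCl | starting material
3 | diethyl 2-allyl-2-(pent-4-yn-1-yl)malonate | C=CCC(CCCC#C)(C(=O)OCC)C(=O)OCC | intermediate
4 | 2-allyl-2-(pent-4-yn-1-yl)propane-1,3-diol | C=CCC(CO)(CO)CCCC#C | intermediate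
5 | 5-allyl-2,2-di-tert-butyl-5-(pent-4-yn-1-yl)-1,3,2-dioxasilinane | C=CCC1(CCCC#C)CO[Si](C(C)(C)C)(C(C)(C)C)OC1 | intermediate
6 | [(1E)-5-(5-allyl-2,2-di-tert-butyl-1,3,2-dioxasilinan-5-yl)-2-methylpent-1-en-1-yl]dimethylaluminium | C[Al](C)/C=C(\C)CCCC1(CC=C)CO[Si](C(C)(C)C)(C(C)(C)C)OC1 | intermediate
7 | lithium butyl[(1E)-5-(5-allyl-2,2-di-tert-butyl-1,3,2-dioxasilinan-5-yl)-2-methylpent-1-en-1-yl]dimethylaluminate | [Li+].CCCC[Al-](C)(C)/C=C(\C)CCCC1(CC=C)CO[Si](C(C)(C)C)(C(C)(C)C)OC1 | intermediate
8 | (2E)-6-(5-allyl-2,2-di-tert-butyl-1,3,2-dioxasilinan-5-yl)-3-methylhex-2-enoic acid | OC(=O)/C=C(\C)CCCC1(CC=C)CO[Si](C(C)(C)C)(C(C)(C)C)OC1 | intermediate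
9 | (R)-4-benzyloxazolidin-2-one | O=C1N[C@H](Cc2ccccc2)CO1 | starting material
10 | mixed anhydride of 8 with pivalic acid | CC(C)(C)C(=O)OC(=O)/C=C(\C)CCCC1(CC=C)CO[Si](C(C)(C)C)(C(C)(C)C)OC1 | intermediate
11 | (4R)-3-[(2E)-6-(5-allyl-2,2-di-tert-butyl-1,3,2-dioxasilinan-5-yl)-3-methylhex-2-enoyl]-4-benzyloxazolidin-2-one | O=C(/C=C(\C)CCCC1(CC=C)CO[Si](C(C)(C)C)(C(C)(C)C)OC1)N1[C@H](Cc2ccccc2)COC1=O | intermediate
12 | (E)-but-2-enal (crotonaldehyde) | C/C=C/C=O | starting material
13 | (4R)-4-benzyl-3-[(2E)-6-{2,2-di-tert-butyl-5-[(2E)-4-oxobut-2-en-1-yl]-1,3,2-dioxasilinan-5-yl}-3-methylhex-2-enoyl]oxazolidin-2-one | O=C/C=C/CC1(CCC/C(C)=C/C(=O)N2[C@H](Cc3ccccc3)COC2=O)CO[Si](C(C)(C)C)(C(C)(C)C)OC1 | intermediate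
14 | (4R)-4-benzyl-3-[(2E)-6-{2,2-di-tert-butyl-5-[(1E,3E)-4-(triethylsilyloxy)buta-1,3-dien-1-yl]-1,3,2-dioxasilinan-5-yl}-3-methylhex-2-enoyl]oxazolidin-2-one | CC[Si](CC)(CC)O/C=C/C=C/C1(CCC/C(C)=C/C(=O)N2[C@H](Cc3ccccc3)COC2=O)CO[Si](C(C)(C)C)(C(C)(C)C)OC1 | intermediate
15 | cycloadduct: trans-fused Δ6-octalin, C4 spiro-silylene, C10 CH3, C9 acyl-(4R)-4-benzyloxazolidin-2-one, C8 OSiEt3 (C8-O, C9-C11, C10-CH3 up; H5 down; 10R) | CC(C)(C)[Si]1(C(C)(C)C)OCC2(CO1)CCC[C@]3(C)[C@@H]2C=C[C@@H](O[Si](CC)(CC)CC)[C@H]3C(=O)N4[C@H](Cc5ccccc5)COC4=O | intermediate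
16 | C11 alcohol: as 15 with C9 CH2OH | CC(C)(C)[Si]1(C(C)(C)C)OCC2(CO1)CCC[C@]3(C)[C@@H]2C=C[C@@H](O[Si](CC)(CC)CC)[C@H]3CO | intermediate
17 | C11 aldehyde: as 15 with C9 CHO | CC(C)(C)[Si]1(C(C)(C)C)OCC2(CO1)CCC[C@]3(C)[C@@H]2C=C[C@@H](O[Si](CC)(CC)CC)[C@H]3C=O | intermediate
18 | (S)-4-methyldihydrofuran-2(3H)-one | C[C@@H]1COC(=O)C1 | starting material
19 | (S)-4-bromo-3-methylbutanoic acid | C[C@@H](CC(=O)O)CBr | intermediate
20 | [(2S)-3-carboxy-2-methylpropyl]triphenylphosphonium bromide | C[C@@H](CC(=O)O)C[P+](c1ccccc1)(c1ccccc1)c1ccccc1.[Br-] | intermediate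
21 | sodium (3S)-3-methyl-4-(triphenyl-λ5-phosphanylidene)butanoate | [Na+].[O-]C(=O)C[C@H](C)C=P(c1ccccc1)(c1ccccc1)c1ccccc1 | intermediate
22 | (3S,4Z)-3-methyl-5-(octalin-9-yl)pent-4-enoic acid, octalin as in 16 | CC(C)(C)[Si]1(C(C)(C)C)OCC2(CO1)CCC[C@]3(C)[C@@H]2C=C[C@@H](O[Si](CC)(CC)CC)[C@H]3/C=C\[C@@H](C)CC(=O)O | intermediate
23 | (3R)-3-methyl-5-(decalin-9-yl)pentanoic acid: trans-decalin, C4 spiro-silylene, C8 OSiEt3 axial, C10 CH3 | CC(C)(C)[Si]1(C(C)(C)C)OCC2(CO1)CCC[C@]3(C)[C@@H]2CC[C@@H](O[Si](CC)(CC)CC)[C@H]3CC[C@@H](C)CC(=O)O | intermediate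
24 | C8 alcohol: as 23 with C8 OH (axial) | CC(C)(C)[Si]1(C(C)(C)C)OCC2(CO1)CCC[C@]3(C)[C@@H]2CC[C@@H](O)[C@H]3CC[C@@H](C)CC(=O)O | intermediate
25 | C8 ketone acid | CC(C)(C)[Si]1(C(C)(C)C)OCC2(CO1)CCC[C@]3(C)[C@@H]2CCC(=O)[C@H]3CC[C@@H](C)CC(=O)O | intermediate
26 | 8(17)-exocyclic alkene acid | CC(C)(C)[Si]1(C(C)(C)C)OCC2(CO1)CCC[C@]3(C)[C@@H]2CCC(=C)[C@H]3CC[C@@H](C)CC(=O)O | intermediate
27 | 8,17-epoxy acid (oxygen equatorial, C17 axial) | CC(C)(C)[Si]1(C(C)(C)C)OCC2(CO1)CCC[C@]3(C)[C@@H]2CC[C@@]4(CO4)[C@H]3CC[C@@H](C)CC(=O)O | intermediate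
28 | 8-hydroxy acid with C4 spiro-silylene (C8 OH equatorial, C8 CH3 axial) | CC(C)(C)[Si]1(C(C)(C)C)OCC2(CO1)CCC[C@]3(C)[C@@H]2CC[C@](C)(O)[C@H]3CC[C@@H](C)CC(=O)O | intermediate
29 | allyl ester of 28 | CC(C)(C)[Si]1(C(C)(C)C)OCC2(CO1)CCC[C@]3(C)[C@@H]2CC[C@](C)(O)[C@H]3CC[C@@H](C)CC(=O)OCC=C | intermediate
30 | triol allyl ester (C4 bis(hydroxymethyl), C8 OH) | OCC1(CO)CCC[C@]2(C)[C@@H]1CC[C@](C)(O)[C@H]2CC[C@@H](C)CC(=O)OCC=C | intermediate
31 | 3-methylbut-2-enoyl chloride (senecioyl chloride) | CC(C)=CC(Cl)=O | starting material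
32 | mono-senecioate: equatorial CH2O-senecioyl, axial CH2OH at C4 | CC(C)=CC(=O)OC[C@@]1(CO)CCC[C@]2(C)[C@@H]1CC[C@](C)(O)[C@H]2CC[C@@H](C)CC(=O)OCC=C | intermediate
33 | axial O-(imidazol-1-ylthiocarbonyl) derivative of 32 | CC(C)=CC(=O)OC[C@@]1(COC(=S)n3ccnc3)CCC[C@]2(C)[C@@H]1CC[C@](C)(O)[C@H]2CC[C@@H](C)CC(=O)OCC=C | intermediate
34 | allyl ester of the target | CC(C)=CC(=O)OC[C@@]1(C)CCC[C@]2(C)[C@@H]1CC[C@](C)(O)[C@H]2CC[C@@H](C)CC(=O)OCC=C | intermediate
35 | CNP0293742.1: (4S,5S,8S,9S,10R,13R)-8-hydroxy-4-(senecioyloxymethyl)labdan-15-oic acid (ent-labdane series, equatorial CH2O ester at C4) | CC(C)=CC(=O)OC[C@@]1(C)CCC[C@]2(C)[C@@H]1CC[C@](C)(O)[C@H]2CC[C@@H](C)CC(=O)O | target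

**Step count and weak points**

Total step count: 25. Longest linear sequence: 23 steps (steps 1–10 and 13–25, from 1); steps 11 and 12 form the side branch that joins at step 13.

Steps most likely to fail:

1. Step 8. The stoichiometric alkylaluminium chloride may desilylate or ionise the triethylsilyl dienol ether before the hindered β,β-disubstituted dienophile reacts, and at the temperature then needed the benzyl group may discriminate the two dienophile faces poorly. The fallback moves the face control from the auxiliary to a chiral Lewis acid used in catalytic amount. It sets out from acid 8, which (through 10) would acylate oxazolidin-2-one to the achiral N-enoyl oxazolidin-2-one F1. Cross-metathesis with 12 would give the enal F2 and silylation the triethylsilyl dienol ether F3. Cyclisation with the divalent copper bis(oxazoline) complex [Cu((S,S)-tBu-box)](SbF6)2 (10 mol %, CH2Cl2), whose square-planar chelate is predicted to open the same dienophile face as the (R)-benzyl auxiliary, would give the octalin imide F4. LiBH4 reduction of F4 comes back to the route at alcohol 16.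

2. Step 22. The acid chloride may discriminate too weakly between the equatorial and the axial hydroxymethyl group, or the ester may migrate between the two 1,3-related oxygens, so that the C4 configuration is eroded. The fallback holds the equatorial position with a bulky silyl placeholder and acylates last. It sets out from triol 30: tert-butyldiphenylsilyl chloride and imidazole would silylate the equatorial arm to the silyl ether F5; thiocarbonylation of the axial alcohol would give the imidazolyl thionocarbonate F6 and radical reduction with Bu3SnH the axial-methyl silyl ether F7; HF·pyridine would free the equatorial alcohol F8. Acylation of its only primary hydroxyl with 31 (pyridine, 4-(dimethylamino)pyridine) comes back to the route at allyl ester 34.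

3. Step 24. Fragmentation of the thionocarbonate radical adduct to a primary neopentyl radical is slow, so that return to the alcohol or addition of stannyl radicals to the allyl ester and the senecioate may compete. The fallback removes the oxygen by an ionic carbonyl reduction. It sets out from 32: Dess–Martin oxidation would give the axial aldehyde F9 and condensation with 4-toluenesulfonyl hydrazide the tosylhydrazone F10. Reduction of F10 with catecholborane followed by NaOAc·3H2O (loss of sulfinate and dinitrogen from the diazene) would give the C4 methyl group and comes back to the route at 34.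

**Further compounds**

F1 | step 8 | 3-[(2E)-6-(5-allyl-2,2-di-tert-butyl-1,3,2-dioxasilinan-5-yl)-3-methylhex-2-enoyl]oxazolidin-2-one | O=C(/C=C(\C)CCCC1(CC=C)CO[Si](C(C)(C)C)(C(C)(C)C)OC1)N1CCOC1=O
F2 | step 8 | 3-[(2E)-6-{2,2-di-tert-butyl-5-[(2E)-4-oxobut-2-en-1-yl]-1,3,2-dioxasilinan-5-yl}-3-methylhex-2-enoyl]oxazolidin-2-one | O=C/C=C/CC1(CCC/C(C)=C/C(=O)N2CCOC2=O)CO[Si](C(C)(C)C)(C(C)(C)C)OC1
F3 | step 8 | 3-[(2E)-6-{2,2-di-tert-butyl-5-[(1E,3E)-4-(triethylsilyloxy)buta-1,3-dien-1-yl]-1,3,2-dioxasilinan-5-yl}-3-methylhex-2-enoyl]oxazolidin-2-one | CC[Si](CC)(CC)O/C=C/C=C/C1(CCC/C(C)=C/C(=O)N2CCOC2=O)CO[Si](C(C)(C)C)(C(C)(C)C)OC1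
F4 | step 8 | cycloadduct as 15 with an unsubstituted oxazolidin-2-one on the C9 carbonyl | CC(C)(C)[Si]1(C(C)(C)C)OCC2(CO1)CCC[C@]3(C)[C@@H]2C=C[C@@H](O[Si](CC)(CC)CC)[C@H]3C(=O)N4CCOC4=O
F5 | step 22 | equatorial C4 CH2O-tert-butyldiphenylsilyl ether of triol 30 (axial CH2OH free) | CC(C)(C)[Si](c1ccccc1)(c1ccccc1)OC[C@@]1(CO)CCC[C@]2(C)[C@@H]1CC[C@](C)(O)[C@H]2CC[C@@H](C)CC(=O)OCC=C
F6 | step 22 | axial O-(imidazol-1-ylthiocarbonyl) derivative of F5 | CC(C)(C)[Si](c1ccccc1)(c1ccccc1)OC[C@@]1(COC(=S)n3ccnc3)CCC[C@]2(C)[C@@H]1CC[C@](C)(O)[C@H]2CC[C@@H](C)CC(=O)OCC=C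
F7 | step 22 | C4 axial-methyl equatorial CH2O-tert-butyldiphenylsilyl ether allyl ester | CC(C)(C)[Si](c1ccccc1)(c1ccccc1)OC[C@@]1(C)CCC[C@]2(C)[C@@H]1CC[C@](C)(O)[C@H]2CC[C@@H](C)CC(=O)OCC=C
F8 | step 22 | C4 axial-methyl equatorial CH2OH allyl ester (8-hydroxy) | OC[C@@]1(C)CCC[C@]2(C)[C@@H]1CC[C@](C)(O)[C@H]2CC[C@@H](C)CC(=O)OCC=C
F9 | step 24 | axial C4 aldehyde of 32 | CC(C)=CC(=O)OC[C@@]1(C=O)CCC[C@]2(C)[C@@H]1CC[C@](C)(O)[C@H]2CC[C@@H](C)CC(=O)OCC=C
F10 | step 24 | 4-toluenesulfonylhydrazone of F9 | CC(C)=CC(=O)OC[C@@]1(/C=N/NS(=O)(=O)c3ccc(C)cc3)CCC[C@]2(C)[C@@H]1CC[C@](C)(O)[C@H]2CC[C@@H](C)CC(=O)OCC=C
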